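**Plan**

- Retrosynthesis: the lactone CH2–O is traced back to an acetal carbon and the ring B benzylic CH2 to a dithiane carbon. The Cβ–C(benzylic, ring B) and Cα–CH2(ring C) bonds are then cut in one operation, leaving a 5-alkoxybutenolide, a ring A–B aryl dithiane and a ring C–D benzylic bromide.
- Enabling feature: in the trans-α,β-dibenzyl-γ-butyrolactone, Cβ (C4) carries the ring B benzyl group and Cα (C3) the ring C benzyl group. These are C4 (acceptor) and C3 (enolate carbon) of a furan-2(5H)-one, so a nucleophile and then an electrophile can be added in turn.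
- Fragment A–B: the C7–C8 bond comes from an aryloxyacetyl imide aldol. Fragment C–D: the C–C bond comes from an arylacetyl imide aldol, and the dihydrofuran ring is then closed through the benzylic C–O bond.
- Forward order: butenolide; A–B dithiane; C–D bromide (the only ring closed before the union); three-component coupling; desulfurisation; acetal-to-lactone conversion with global deprotection.
- Stereochemistry: lactone C3/C4 are relayed from the menthyloxy acetal centre, itself fixed by (−)-menthol and crystallisation. The A–B unit takes C8 from an (R)-oxazolidinone syn aldol and C7 from a Mitsunobu inversion. The dihydrobenzofuran takes C3 from an (S)-oxazolidinone aldol and C2 from trans-selective cyclisation.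

Key step: step 20

Remark: a boron aldol of an aryloxyacetyl imide delivers the syn (threo) pair of centres, so the erythro A–B unit is reached by one benzylic inversion; every compound marked as starting material in the list is taken as a catalogue chemical.

**Route**

Step 1
Reactants: 1 furfural
Product: 2 5-hydroxyfuran-2(5H)-one (racemic lactol)
Conditions: O2, rose bengal (cat.), hν (visible), MeOH, rt
Reagents that add atoms: dioxygen, O=O
Why: Singlet-oxygen [4+2] cycloaddition to the furan followed by methanolysis of the endoperoxide, which expels the formyl carbon as methyl formate, is the established photo-oxygenation route to this hydroxybutenolide.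

Step 2
Reactants: 2 5-hydroxyfuran-2(5H)-one; 3 (1R,2S,5R)-menthol
Product: 4 (5R)-5-[(1R,2S,5R)-menthyloxy]furan-2(5H)-one
Conditions: CSA (cat.), toluene, reflux (Dean–Stark); crystallisation from petroleum ether, −20 °C, mother liquor re-equilibrated with CSA
Reagents that add atoms: none
Why: Acid-catalysed acetalisation of the lactol gives both C5 epimers, which interconvert under the acid, and crystallisation should remove the (5R) epimer (crystallisation-driven epimer enrichment), so C5 is fixed relative to the three menthol centres.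

Step 3
Reactants: 5 vanillin
Product: 6 4-[(tert-butyldimethylsilyl)oxy]-3-methoxybenzaldehyde
Conditions: TBSCl, imidazole, DMF, rt
Reagents that add atoms: tert-butyldimethylsilyl chloride, CC(C)(C)[Si](C)(C)Cl
Why: Imidazole-promoted silylation of the phenol (silyl ether formation) masks the future ring A hydroxyl against the boron aldol, Mitsunobu and organolithium steps.

Step 4
Reactants: 7 (4-formyl-2-methoxyphenoxy)acetic acid
Product: 8 [4-(1,3-dithian-2-yl)-2-methoxyphenoxy]acetic acid
Conditions: HS(CH2)3SH, BF3·OEt2 (cat.), CH2Cl2–AcOH, rt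
Reagents that add atoms: propane-1,3-dithiol, SCCCS
Why: Lewis-acid-catalysed dithioacetalisation is selective for the aldehyde and installs the future carbanion site of ring B before any acid-labile group is present.

Step 5
Reactants: 8 [4-(1,3-dithian-2-yl)-2-methoxyphenoxy]acetic acid
Product: 10 (4R)-4-benzyl-3-{[4-(1,3-dithian-2-yl)-2-methoxyphenoxy]acetyl}-1,3-oxazolidin-2-one, via mixed pivalic anhydride 9 (not isolated)
Conditions: PivCl, Et3N, THF, −20 °C; then (R)-4-benzyl-1,3-oxazolidin-2-one, LiCl, rt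
Reagents that add atoms: (R)-4-benzyl-1,3-oxazolidin-2-one, O=C1N[C@H](Cc2ccccc2)CO1
Why: N-acylation of the oxazolidinone through the mixed pivalic anhydride is the standard entry to aryloxyacetyl imides.

Step 6
Reactants: 10 (4R)-4-benzyl-3-{[4-(1,3-dithian-2-yl)-2-methoxyphenoxy]acetyl}-1,3-oxazolidin-2-one; 6 4-[(tert-butyldimethylsilyl)oxy]-3-methoxybenzaldehyde
Product: 12 (4R)-4-benzyl-3-[(2R,3S)-3-{4-[(tert-butyldimethylsilyl)oxy]-3-methoxyphenyl}-2-[4-(1,3-dithian-2-yl)-2-methoxyphenoxy]-3-hydroxypropanoyl]-1,3-oxazolidin-2-one (syn adduct), via Z boron enolate 11 (not isolated)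
Conditions: Bu2BOTf, i-Pr2NEt, CH2Cl2, 0 °C; then 6, −78 → 0 °C; pH 7 buffer–MeOH work-up without peroxide
Reagents that add atoms: none
Why: In this Evans boron aldol reaction the Z enolate reacts through a chair Zimmerman–Traxler transition state on the face away from the auxiliary benzyl group, which should set C2 as R and C3 as S (syn), and the peroxide-free work-up spares the dithiane.

Step 7
Reactants: 12 syn aldol adduct
Product: 13 (1R,2R)-3-[(4R)-4-benzyl-2-oxo-1,3-oxazolidin-3-yl]-1-{4-[(tert-butyldimethylsilyl)oxy]-3-methoxyphenyl}-2-[4-(1,3-dithian-2-yl)-2-methoxyphenoxy]-3-oxopropyl 4-nitrobenzoate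
Conditions: 4-O2NC6H4CO2H, PPh3, DIAD, THF, 0 °C → rt
Reagents that add atoms: 4-nitrobenzoic acid, O=C(O)c1ccc([N+](=O)[O-])cc1
Why: Mitsunobu esterification displaces the benzylic oxyphosphonium by 4-nitrobenzoate in an SN2 manner, inverting the carbinol centre from S to R (threo to erythro), while allylic 1,3-strain in the imide keeps the neighbouring C–H bond out of alignment for β-elimination.

Step 8
Reactants: 13 inverted 4-nitrobenzoate
Product: 14 (1R,2S)-1-{4-[(tert-butyldimethylsilyl)oxy]-3-methoxyphenyl}-2-[4-(1,3-dithian-2-yl)-2-methoxyphenoxy]propane-1,3-diol (erythro)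
Conditions: LiBH4, THF (MeOH, 2 equiv), 0 °C → rt
Reagents that add atoms: none
Why: Borohydride reduction cleaves the imide reductively to the primary alcohol and removes the 4-nitrobenzoate without touching either stereocentre, so the erythro diol should result and the auxiliary is recoverable.

Step 9
Reactants: 14 erythro diol
Product: 15 (4R,5S)-4-{4-[(tert-butyldimethylsilyl)oxy]-3-methoxyphenyl}-5-[4-(1,3-dithian-2-yl)-2-methoxyphenoxy]-2,2-dimethyl-1,3-dioxane
Conditions: Me2C(OMe)2, PPTS (cat.), CH2Cl2, rt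
Reagents that add atoms: 2,2-dimethoxypropane, COC(C)(C)OC
Why: Acid-catalysed transketalisation closes the 1,3-dioxane on the only diol present, PPTS being too weak to ionise the benzylic C–O bond or to disturb the dithiane and the aryl silyl ether.

Step 10
Reactants: 16 methyl 3-bromo-4-hydroxy-5-methoxybenzoate (methyl 5-bromovanillate)
Product: 17 methyl 4-(benzyloxy)-3-bromo-5-methoxybenzoate
Conditions: BnBr, K2CO3, DMF, rt
Reagents that add atoms: benzyl bromide, BrCc1ccccc1
Why: Williamson etherification protects the hindered ring C phenol as a benzyl ether that withstands the zinc enolate coupling, TFA and the boron aldol.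

Step 11
Reactants: 17 methyl 4-(benzyloxy)-3-bromo-5-methoxybenzoate
Product: 18 methyl 4-(benzyloxy)-3-(2-tert-butoxy-2-oxoethyl)-5-methoxybenzoate
Conditions: BrZnCH2CO2t-Bu, [PdBr(P(t-Bu)3)]2 (cat.), THF, rt
Reagents that add atoms: (2-tert-butoxy-2-oxoethyl)zinc bromide, Br[Zn]CC(=O)OC(C)(C)C
Why: Palladium-catalysed cross-coupling of the Reformatsky reagent with the aryl bromide (Negishi-type α-arylation of a zinc ester enolate) runs under neutral conditions that leave the methyl ester untouched.

Step 12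
Reactants: 18 tert-butyl arylacetate
Product: 19 [2-(benzyloxy)-3-methoxy-5-(methoxycarbonyl)phenyl]acetic acid
Conditions: TFA, CH2Cl2, 0 °C → rt
Reagents that add atoms: none
Why: Acidolysis of the tert-butyl ester with loss of isobutene frees the arylacetic acid, while the methyl ester and the benzyl aryl ether are stable to TFA.

Step 13
Reactants: 19 arylacetic acid
Product: 21 methyl 4-(benzyloxy)-3-{2-[(4S)-4-benzyl-2-oxo-1,3-oxazolidin-3-yl]-2-oxoethyl}-5-methoxybenzoate, via mixed pivalic anhydride 20 (not isolated)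
Conditions: PivCl, Et3N, THF, −20 °C; then (S)-4-benzyl-1,3-oxazolidin-2-one, LiCl, rt
Reagents that add atoms: (S)-4-benzyl-1,3-oxazolidin-2-one, O=C1N[C@@H](Cc2ccccc2)CO1
Why: N-acylation through the mixed pivalic anhydride attaches the auxiliary to the arylacetic acid under conditions that do not affect the benzoate ester.

Step 14
Reactants: 21 arylacetyl imide; 22 4-(benzyloxy)-3-methoxybenzaldehyde
Product: 24 methyl 4-(benzyloxy)-3-[(2S,3S)-1-[(4S)-4-benzyl-2-oxo-1,3-oxazolidin-3-yl]-3-[4-(benzyloxy)-3-methoxyphenyl]-3-hydroxy-1-oxopropan-2-yl]-5-methoxybenzoate (syn adduct), via Z boron enolate 23 (not isolated)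
Conditions: Bu2BOTf, i-Pr2NEt, CH2Cl2, 0 °C; then 22, −78 → 0 °C; pH 7 buffer–MeOH work-up
Reagents that add atoms: none
Why: In this Evans boron aldol reaction the Z enolate of the arylacetyl imide adds through a chair transition state on the face opposite the auxiliary benzyl group, which should set the aryl-bearing carbon as S (the future C3 of the dihydrobenzofuran) and the carbinol carbon as S.

Step 15
Reactants: 24 syn aldol adduct
Product: 25 methyl 4-(benzyloxy)-3-[(1S,2R)-1-[4-(benzyloxy)-3-methoxyphenyl]-1,3-dihydroxypropan-2-yl]-5-methoxybenzoate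
Conditions: NaBH4, THF–H2O, 0 °C → rt
Reagents that add atoms: none
Why: NaBH4 in wet THF reduces the activated imide carbonyl to the primary alcohol (reductive removal of the auxiliary) but not the deactivated methyl benzoate, and the aryl-bearing centre cannot epimerise at the alcohol oxidation level.

Step 16
Reactants: 25 dibenzyl diol
Product: 27 methyl (2S,3R)-2-(4-hydroxy-3-methoxyphenyl)-3-(hydroxymethyl)-7-methoxy-2,3-dihydro-1-benzofuran-5-carboxylate, via tetraol 26 (not isolated)
Conditions: H2 (1 atm), 10% Pd/C, EtOAc, rt; filter; then HCl (0.2 M), dioxane–H2O, 50 °C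
Reagents that add atoms: none
Why: Hydrogenolysis frees both phenols, and acid then ionises the para-hydroxybenzylic alcohol to a quinone-methide-like cation that the ortho phenol traps in a 5-exo closure of the dihydrofuran ring; since this benzylic C–O bond can re-ionise, C2 should settle trans to the C3 hydroxymethyl group (2S) under thermodynamic control.

Step 17
Reactants: 27 dihydrobenzofuran phenol alcohol
Product: 28 methyl (2S,3R)-2-{4-[(tert-butyldimethylsilyl)oxy]-3-methoxyphenyl}-3-{[(tert-butyldimethylsilyl)oxy]methyl}-7-methoxy-2,3-dihydro-1-benzofuran-5-carboxylate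
Conditions: TBSCl (excess), imidazole, DMF, rt
Reagents that add atoms: tert-butyldimethylsilyl chloride, CC(C)(C)[Si](C)(C)Cl
Why: Silylation of the phenol and the primary alcohol (silyl ether formation) leaves the ester as the only reducible group.

Step 18
Reactants: 28 bis-silyl ester
Product: 29 [(2S,3R)-2-{4-[(tert-butyldimethylsilyl)oxy]-3-methoxyphenyl}-3-{[(tert-butyldimethylsilyl)oxy]methyl}-7-methoxy-2,3-dihydro-1-benzofuran-5-yl]methanol
Conditions: i-Bu2AlH, CH2Cl2, −78 → 0 °C; aq. potassium sodium tartrate (KNaC4H4O6)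
Reagents that add atoms: none
Why: Hydride reduction of the methyl ester gives the benzylic alcohol, and both silyl ethers tolerate the aluminium hydride at low temperature.

Step 19
Reactants: 29 benzylic alcohol
Product: 30 (2S,3R)-5-(bromomethyl)-2-{4-[(tert-butyldimethylsilyl)oxy]-3-methoxyphenyl}-3-{[(tert-butyldimethylsilyl)oxy]methyl}-7-methoxy-2,3-dihydro-1-benzofuran
Conditions: CBr4, PPh3, 2,6-lutidine, CH2Cl2, 0 °C; used at once
Reagents that add atoms: carbon tetrabromide, BrC(Br)(Br)Br
Why: The Appel reaction activates the alcohol as an oxyphosphonium that bromide displaces under neutral conditions, so the silyl ethers and the benzylic ring C–O bond should survive.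

Step 20
Reactants: 15 A–B acetonide dithiane; 4 (5R)-5-menthyloxyfuran-2(5H)-one; 30 C–D benzylic bromide
Product: 33 (3R,4R,5R)-3-[(C–D dihydrobenzofuran-5-yl)methyl]-4-[2-(A–B aryl)-1,3-dithian-2-yl]-5-[(1R,2S,5R)-menthyloxy]dihydrofuran-2(3H)-one (3,4-trans-4,5-trans; full structure in the list), via lithiated dithiane 31 (not isolated), via lithium enolate 32 (not isolated)
Conditions: n-BuLi, THF, −78 °C; then 4, −78 °C; then 30, DMPU, −78 → −20 °C; aq. NH4Cl
Reagents that add atoms: none
Why: n-BuLi removes the acidic 2-H of the 2-aryl-1,3-dithiane to give the sulfur-stabilised benzylic anion 31, which adds 1,4 (Michael addition) to C4 of butenolide 4, and the lithium enolate 32 so formed is C-benzylated (SN2) by bromide 30 once DMPU is added. The closest known reaction type is the tandem conjugate addition–enolate alkylation of lithiated dithioacetals with 5-alkoxyfuran-2(5H)-ones used for trans-dibenzylbutyrolactone lignans. No ring is closed, and both benzylic C–C bonds of the lactone are made on the intact five-membered ring. C4 should become R because the anion enters anti to the C5 menthyloxy group, and C3 should become R because the bromide enters anti to the bulky dithianyl group at C4. The step needs 1,4- over 1,2-addition, which the soft, hindered, doubly sulfur-stabilised anion at −78 °C secures, and C- over O-alkylation without proton exchange, which the reactive electron-rich benzylic bromide, the lithium counter-ion and the polar cosolvent secure. The silyl ethers, the acetonide and the dihydrobenzofuran offer no competing acidic or electrophilic site under these conditions.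

Step 21
Reactants: 33 dithianyl lactone acetal
Product: 34 (3R,4R,5R)-3-[(C–D dihydrobenzofuran-5-yl)methyl]-4-[(A–B aryl)methyl]-5-[(1R,2S,5R)-menthyloxy]dihydrofuran-2(3H)-one
Conditions: NiCl2·6H2O, NaBH4, MeOH–THF, 0 °C
Reagents that add atoms: none
Why: Nickel boride formed in the flask cleaves both C–S bonds reductively (desulfurisation), turning the dithiane carbon into the ring B benzylic CH2 without touching the lactone acetal, the silyl ethers or the benzylic C–O bonds.

Step 22
Reactants: 34 desulfurised lactone acetal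
Product: 37 target (3R,4R)-lactone, via seco hydroxy acid 35 (not isolated), via protected lactone 36 (not isolated)
Conditions: NaBH4, KOH, THF–H2O, rt; then HCl (to about 1 M), THF–H2O, rt
Reagents that add atoms: none
Why: Hydroxide opens the pseudo-ester to the carboxylate and the aldehyde with loss of menthol, NaBH4 reduces the aldehyde at once so that C4 does not epimerise, KOH also cleaves the two aryl silyl ethers, and acidification then closes the γ-lactone and hydrolyses the acetonide and the primary silyl ether (saponification, carbonyl reduction, lactonisation, acetal and silyl ether hydrolysis).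

**Compound list**

1 | furfural | O=Cc1ccco1 | starting material
2 | 5-hydroxyfuran-2(5H)-one (racemic) | O=C1C=CC(O)O1 | intermediate
3 | (1R,2S,5R)-menthol | C[C@@H]1CC[C@H]([C@@H](C1)O)C(C)C | starting material
4 | (5R)-5-[(1R,2S,5R)-menthyloxy]furan-2(5H)-one | O=C1C=C[C@H](O[C@@H]2C[C@H](C)CC[C@H]2C(C)C)O1 | intermediate
5 | vanillin | COc1cc(C=O)ccc1O | starting material
6 | 4-[(tert-butyldimethylsilyl)oxy]-3-methoxybenzaldehyde | COc1cc(C=O)ccc1O[Si](C)(C)C(C)(C)C | intermediate
7 | (4-formyl-2-methoxyphenoxy)acetic acid | COc1cc(C=O)ccc1OCC(=O)O | starting material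
8 | [4-(1,3-dithian-2-yl)-2-methoxyphenoxy]acetic acid | COc1cc(C2SCCCS2)ccc1OCC(=O)O | intermediate
9 | mixed anhydride of 8 with pivalic acid | COc1cc(C2SCCCS2)ccc1OCC(=O)OC(=O)C(C)(C)C | intermediate
10 | (4R)-4-benzyl-3-{[4-(1,3-dithian-2-yl)-2-methoxyphenoxy]acetyl}-1,3-oxazolidin-2-one | COc1cc(C2SCCCS2)ccc1OCC(=O)N1[C@H](Cc2ccccc2)COC1=O | intermediate
11 | (Z)-dibutylboron enolate of 10 | CCCCB(CCCC)O/C(=C\Oc1ccc(C2SCCCS2)cc1OC)N1[C@H](Cc2ccccc2)COC1=O | intermediate
12 | (4R)-4-benzyl-3-[(2R,3S)-3-(4-silyloxy-3-methoxyphenyl)-2-[4-(1,3-dithian-2-yl)-2-methoxyphenoxy]-3-hydroxypropanoyl]-1,3-oxazolidin-2-one (syn, threo) | COc1cc([C@H](O)[C@H](C(=O)N2[C@H](Cc3ccccc3)COC2=O)Oc2ccc(C3SCCCS3)cc2OC)ccc1O[Si](C)(C)C(C)(C)C | intermediate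
13 | (2R,3R) 4-nitrobenzoate of 12 inverted at the benzylic carbon (erythro) | COc1cc([C@@H](OC(=O)c2ccc([N+](=O)[O-])cc2)[C@H](C(=O)N2[C@H](Cc3ccccc3)COC2=O)Oc2ccc(C3SCCCS3)cc2OC)ccc1O[Si](C)(C)C(C)(C)C | intermediate
14 | (1R,2S)-1-(4-silyloxy-3-methoxyphenyl)-2-[4-(1,3-dithian-2-yl)-2-methoxyphenoxy]propane-1,3-diol (erythro) | COc1cc([C@@H](O)[C@H](CO)Oc2ccc(C3SCCCS3)cc2OC)ccc1O[Si](C)(C)C(C)(C)C | intermediate
15 | (4R,5S)-4-(4-silyloxy-3-methoxyphenyl)-5-[4-(1,3-dithian-2-yl)-2-methoxyphenoxy]-2,2-dimethyl-1,3-dioxane | COc1cc([C@@H](OC(C)(C)OC2)[C@H]2Oc2ccc(C3SCCCS3)cc2OC)ccc1O[Si](C)(C)C(C)(C)C | intermediate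
16 | methyl 3-bromo-4-hydroxy-5-methoxybenzoate | COC(=O)c1cc(Br)c(O)c(OC)c1 | starting material
17 | methyl 4-(benzyloxy)-3-bromo-5-methoxybenzoate | COC(=O)c1cc(Br)c(OCc2ccccc2)c(OC)c1 | intermediate
18 | methyl 4-(benzyloxy)-3-(2-tert-butoxy-2-oxoethyl)-5-methoxybenzoate | COC(=O)c1cc(CC(=O)OC(C)(C)C)c(OCc2ccccc2)c(OC)c1 | intermediate
19 | [2-(benzyloxy)-3-methoxy-5-(methoxycarbonyl)phenyl]acetic acid | COC(=O)c1cc(CC(=O)O)c(OCc2ccccc2)c(OC)c1 | intermediate
20 | mixed anhydride of 19 with pivalic acid | COC(=O)c1cc(CC(=O)OC(=O)C(C)(C)C)c(OCc2ccccc2)c(OC)c1 | intermediate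
21 | methyl 4-(benzyloxy)-3-{2-[(4S)-4-benzyl-2-oxo-1,3-oxazolidin-3-yl]-2-oxoethyl}-5-methoxybenzoate | COC(=O)c1cc(CC(=O)N2[C@@H](Cc3ccccc3)COC2=O)c(OCc2ccccc2)c(OC)c1 | intermediate
22 | 4-(benzyloxy)-3-methoxybenzaldehyde | COc1cc(C=O)ccc1OCc1ccccc1 | starting material
23 | (Z)-dibutylboron enolate of 21 | CCCCB(CCCC)O/C(=C\c1cc(C(=O)OC)cc(OC)c1OCc1ccccc1)N1[C@@H](Cc2ccccc2)COC1=O | intermediate
24 | (2S,3S) syn aldol adduct of 21 and 22 | COC(=O)c1cc([C@H](C(=O)N2[C@@H](Cc3ccccc3)COC2=O)[C@H](O)c2ccc(OCc3ccccc3)c(OC)c2)c(OCc2ccccc2)c(OC)c1 | intermediate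
25 | methyl 4-(benzyloxy)-3-[(1S,2R)-1-[4-(benzyloxy)-3-methoxyphenyl]-1,3-dihydroxypropan-2-yl]-5-methoxybenzoate | COC(=O)c1cc([C@H](CO)[C@H](O)c2ccc(OCc3ccccc3)c(OC)c2)c(OCc2ccccc2)c(OC)c1 | intermediate
26 | methyl 3-[(1S,2R)-1,3-dihydroxy-1-(4-hydroxy-3-methoxyphenyl)propan-2-yl]-4-hydroxy-5-methoxybenzoate | COC(=O)c1cc([C@H](CO)[C@H](O)c2ccc(O)c(OC)c2)c(O)c(OC)c1 | intermediate
27 | methyl (2S,3R)-2-(4-hydroxy-3-methoxyphenyl)-3-(hydroxymethyl)-7-methoxy-2,3-dihydro-1-benzofuran-5-carboxylate (trans) | COC(=O)c1cc(OC)c2c(c1)[C@H](CO)[C@@H](c1ccc(O)c(OC)c1)O2 | intermediate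
28 | bis(tert-butyldimethylsilyl) ether of 27 (phenol and primary alcohol) | COC(=O)c1cc(OC)c2c(c1)[C@H](CO[Si](C)(C)C(C)(C)C)[C@@H](c1ccc(O[Si](C)(C)C(C)(C)C)c(OC)c1)O2 | intermediate
29 | (2S,3R) 5-(hydroxymethyl) dihydrobenzofuran bis-silyl ether | OCc1cc(OC)c2c(c1)[C@H](CO[Si](C)(C)C(C)(C)C)[C@@H](c1ccc(O[Si](C)(C)C(C)(C)C)c(OC)c1)O2 | intermediate
30 | (2S,3R) 5-(bromomethyl) dihydrobenzofuran bis-silyl ether | BrCc1cc(OC)c2c(c1)[C@H](CO[Si](C)(C)C(C)(C)C)[C@@H](c1ccc(O[Si](C)(C)C(C)(C)C)c(OC)c1)O2 | intermediate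
31 | 2-lithio derivative of 15 | COc1cc([C@@H](OC(C)(C)OC2)[C@H]2Oc2ccc(C3([Li])SCCCS3)cc2OC)ccc1O[Si](C)(C)C(C)(C)C | intermediate
32 | lithium enolate of the (4R,5R) conjugate adduct of 31 and 4 | COc1cc([C@@H](OC(C)(C)OC2)[C@H]2Oc2ccc(C3(SCCCS3)[C@@H]3C=C(O[Li])O[C@H]3O[C@@H]3C[C@H](C)CC[C@H]3C(C)C)cc2OC)ccc1O[Si](C)(C)C(C)(C)C | intermediate
33 | (3R,4R,5R)-3-benzyl-4-(2-aryl-1,3-dithian-2-yl)-5-menthyloxy lactone carrying rings A to D, acetonide and three silyl ethers | COc1cc([C@@H](OC(C)(C)OC2)[C@H]2Oc2ccc(C3(SCCCS3)[C@H]3[C@H](O[C@@H]4C[C@H](C)CC[C@H]4C(C)C)OC(=O)[C@@H]3Cc3cc(OC)c4c(c3)[C@H](CO[Si](C)(C)C(C)(C)C)[C@@H](c3ccc(O[Si](C)(C)C(C)(C)C)c(OC)c3)O4)cc2OC)ccc1O[Si](C)(C)C(C)(C)C | intermediate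
34 | (3R,4R,5R)-3,4-dibenzyl-5-menthyloxy lactone (dithiane replaced by CH2) | COc1cc([C@@H](OC(C)(C)OC2)[C@H]2Oc2ccc(C[C@H]3[C@H](O[C@@H]4C[C@H](C)CC[C@H]4C(C)C)OC(=O)[C@@H]3Cc3cc(OC)c4c(c3)[C@H](CO[Si](C)(C)C(C)(C)C)[C@@H](c3ccc(O[Si](C)(C)C(C)(C)C)c(OC)c3)O4)cc2OC)ccc1O[Si](C)(C)C(C)(C)C | intermediate
35 | (2R,3R)-2,3-dibenzyl-4-hydroxybutanoic acid with free phenols, acetonide and primary silyl ether (present as its potassium salt) | COc1cc([C@@H](OC(C)(C)OC2)[C@H]2Oc2ccc(C[C@@H](CO)[C@H](C(=O)O)Cc3cc(OC)c4c(c3)[C@H](CO[Si](C)(C)C(C)(C)C)[C@@H](c3ccc(O)c(OC)c3)O4)cc2OC)ccc1O | intermediate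
36 | (3R,4R)-lactone with free phenols, acetonide and primary silyl ether | COc1cc([C@@H](OC(C)(C)OC2)[C@H]2Oc2ccc(C[C@H]3COC(=O)[C@@H]3Cc3cc(OC)c4c(c3)[C@H](CO[Si](C)(C)C(C)(C)C)[C@@H](c3ccc(O)c(OC)c3)O4)cc2OC)ccc1O | intermediate
37 | (3R,4R)-3-{[(2S,3R)-2-(4-hydroxy-3-methoxyphenyl)-3-(hydroxymethyl)-7-methoxy-2,3-dihydro-1-benzofuran-5-yl]methyl}-4-(4-{[(1R,2S)-1,3-dihydroxy-1-(4-hydroxy-3-methoxyphenyl)propan-2-yl]oxy}-3-methoxybenzyl)dihydrofuran-2(3H)-one | COc1cc([C@@H](O)[C@H](CO)Oc2ccc(C[C@H]3COC(=O)[C@@H]3Cc3cc(OC)c4c(c3)[C@H](CO)[C@@H](c3ccc(O)c(OC)c3)O4)cc2OC)ccc1O | target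

**Step count**

Total step count: 22. Longest linear sequence: 13 steps (steps 10 to 22, from 16 to 37).

**Steps most likely to fail**

Step 7. The activated benzylic hydroxyl may be lost by β-elimination across C2–C3, or the electron-rich benzylic oxyphosphonium may ionise so that inversion is incomplete; the β-acyloxy aldehyde passed through in step 8 can eliminate as well. The fallback sets out from 12 and moves the inversion to a compound without a carbonyl group next to the stereocentres. Compound 12 is reduced with LiBH4 (THF, 0 °C) to the threo diol (1S,2S)-1-(4-silyloxy-3-methoxyphenyl)-2-[4-(1,3-dithian-2-yl)-2-methoxyphenoxy]propane-1,3-diol F1. The primary hydroxyl is acylated selectively (PivCl, pyridine, CH2Cl2, 0 °C) to the 3-pivalate F2. The remaining benzylic alcohol is inverted under Mitsunobu conditions (4-nitrobenzoic acid, PPh3, DIAD) to the erythro 1-(4-nitrobenzoate) 3-pivalate F3. LiBH4 then removes both acyl groups and the route is rejoined at 14.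

Step 20. The second stage may fail: C-benzylation of the lithium enolate, flanked by the quaternary dithiane carbon, can be outrun by proton transfer or by decay of the labile electron-rich bromide, leaving the simple conjugate adduct. The fallback sets out from 15 and 4 and separates the two bond formations. The anion of 15 is added to 4 and the enolate is quenched with NH4Cl to give the trans 4-(2-aryl-1,3-dithian-2-yl)-5-menthyloxy lactone F4. NiCl2·6H2O and NaBH4 desulfurise it to the (4R,5R)-4-benzyl-5-menthyloxy lactone F5. The less hindered enolate of F5 (LiN(i-Pr)2, THF, −78 °C) is then alkylated with 30 anti to the C4 benzyl group, which returns the route at 34.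

Step 22. In the acidic stage the benzylic C7–O bond para to the freed ring A phenol may ionise (epimerisation towards the threo isomer or ether exchange), and ring closure and deprotection may run at different rates and leave mixtures. The fallback sets out from 34 and replaces the single strong-acid stage by staged, mostly non-acidic cleavage. After the NaBH4/KOH stage the mixture is brought only to about pH 3 with citric acid at 0 °C and lactone 36 is isolated. Bu4NF buffered with AcOH (THF, 0 °C) cleaves the primary silyl ether to give the acetonide lactone with free phenols and free primary alcohol F6. The acetonide is then hydrolysed with 80% aqueous AcOH at rt, which returns the route at 37.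

Further compounds
F1 | step 7 | (1S,2S)-1-{4-[(tert-butyldimethylsilyl)oxy]-3-methoxyphenyl}-2-[4-(1,3-dithian-2-yl)-2-methoxyphenoxy]propane-1,3-diol (threo) | COc1cc([C@H](O)[C@H](CO)Oc2ccc(C3SCCCS3)cc2OC)ccc1O[Si](C)(C)C(C)(C)C
F2 | step 7 | 3-pivalate of F1 | COc1cc([C@H](O)[C@H](COC(=O)C(C)(C)C)Oc2ccc(C3SCCCS3)cc2OC)ccc1O[Si](C)(C)C(C)(C)C
F3 | step 7 | erythro 1-(4-nitrobenzoate) 3-pivalate (benzylic carbon inverted to R) | COc1cc([C@@H](OC(=O)c2ccc([N+](=O)[O-])cc2)[C@H](COC(=O)C(C)(C)C)Oc2ccc(C3SCCCS3)cc2OC)ccc1O[Si](C)(C)C(C)(C)C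
F4 | step 20 | (4R,5R)-4-[2-(A–B aryl)-1,3-dithian-2-yl]-5-[(1R,2S,5R)-menthyloxy]dihydrofuran-2(3H)-one | COc1cc([C@@H](OC(C)(C)OC2)[C@H]2Oc2ccc(C3(SCCCS3)[C@H]3[C@H](O[C@@H]4C[C@H](C)CC[C@H]4C(C)C)OC(=O)C3)cc2OC)ccc1O[Si](C)(C)C(C)(C)C
F5 | step 20 | (4R,5R)-4-[(A–B aryl)methyl]-5-[(1R,2S,5R)-menthyloxy]dihydrofuran-2(3H)-one | COc1cc([C@@H](OC(C)(C)OC2)[C@H]2Oc2ccc(C[C@H]3[C@H](O[C@@H]4C[C@H](C)CC[C@H]4C(C)C)OC(=O)C3)cc2OC)ccc1O[Si](C)(C)C(C)(C)C
F6 | step 22 | (3R,4R)-lactone with free phenols and free primary alcohol, acetonide retained | COc1cc([C@@H](OC(C)(C)OC2)[C@H]2Oc2ccc(C[C@H]3COC(=O)[C@@H]3Cc3cc(OC)c4c(c3)[C@H](CO)[C@@H](c3ccc(O)c(OC)c3)O4)cc2OC)ccc1O
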